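**Retrosynthetic overview**
1. C2–C1' is made last and sets (2S). Chromone 9 becomes a C2-bound nickel homoenolate, so C2 turns nucleophilic, and it is joined to aryl iodide 10. Two electrophilic carbons are coupled under Mn reduction.
2. C8–prenyl comes from a para-Claisen–Cope shift of the 5-O-prenyl ether 6. This fixes the 8-regiochemistry and frees 5-OH without protecting groups.
3. Ring C is built once, as the chromone, from acetophenone 2 plus one carbon (DMF-DMA). Rings A and B are bought.
4. Order: ring A (bought), ring C (step 2), prenyl (steps 3–4), then ring B attached while ring C drops to the chromanone level (step 5).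

Assumption: the facial sense of the new nickel step cannot be predicted, so the (S,S)-ligand is written and its antipode is used if it gives (2R); 2-iodo-1,3,5-trimethoxybenzene is taken as a catalogue compound.

**Step 1**
Reactants: 1 1-(2,4,6-trihydroxyphenyl)ethanone (phloroacetophenone)
Product: 2 1-(2,6-dihydroxy-4-methoxyphenyl)ethanone
Conditions: Me2SO4 (1.0 equiv), K2CO3 (1.0 equiv), acetone, reflux
Reagents that add atoms: dimethyl sulfate, COS(=O)(=O)OC
Why: Williamson-type O-methylation, in which the 4-OH is the most acidic hydroxyl and the only one not hydrogen-bonded to the acetyl C=O, so one equivalent of the hard electrophile caps it selectively (no stereocentre).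

**Step 2**
Reactants: 2 1-(2,6-dihydroxy-4-methoxyphenyl)ethanone
Product: 4 5-hydroxy-7-methoxy-4H-chromen-4-one, via enaminone 3 (not isolated)
Conditions: DMF-DMA (2 equiv), toluene, 90 °C; evaporate; conc. HCl, CH2Cl2, 40 °C
Reagents that add atoms: N,N-dimethylformamide dimethyl acetal, COC(OC)N(C)C
Why: Enaminone chromone synthesis, in which the acetyl CH3 condenses to the vinylogous amide 3 and acid triggers addition–elimination of an ortho-OH with loss of Me2NH to close ring C; the two ortho-hydroxyls of 2 are equivalent, so only one chromone can form.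

**Step 3**
Reactants: 4 5-hydroxy-7-methoxy-4H-chromen-4-one; 5 1-bromo-3-methylbut-2-ene (prenyl bromide)
Product: 6 7-methoxy-5-[(3-methylbut-2-en-1-yl)oxy]-4H-chromen-4-one
Conditions: K2CO3 (2 equiv), DMF, 50 °C
Reagents that add atoms: none
Why: Williamson ether synthesis (SN2), in which 4 has a single OH so over-alkylation is impossible, and K2CO3 in DMF breaks the chelate well enough for O-alkylation by the reactive allylic bromide.

**Step 4**
Reactants: 6 7-methoxy-5-[(3-methylbut-2-en-1-yl)oxy]-4H-chromen-4-one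
Product: 9 5-hydroxy-7-methoxy-8-(3-methylbut-2-en-1-yl)-4H-chromen-4-one, via ortho-dienone 7 (not isolated), via para-dienone 8 (not isolated)
Conditions: Eu(fod)3 (10 mol%), PhCl, 85 °C
Reagents that add atoms: none
Why: Tandem aromatic Claisen/Cope rearrangement (para-Claisen–Cope), in which the oxophilic europium chelate speeds the [3,3] shift to C6 (7), a second [3,3] shift carries the group on to C8 (8), and tautomerisation gives the chelated phenol 9, so prenyl lands at C8 only and 5-OH is freed.

**Step 5**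
Reactants: 9 5-hydroxy-7-methoxy-8-(3-methylbut-2-en-1-yl)-4H-chromen-4-one; 10 2-iodo-1,3,5-trimethoxybenzene
Product: 13 (2S)-5-hydroxy-7-methoxy-8-(3-methylbut-2-en-1-yl)-2-(2,4,6-trimethoxyphenyl)-2,3-dihydro-4H-chromen-4-one, via nickel homoenolate 11 (not isolated), via silyl enol ether 12 (not isolated)
Conditions: iodide 10 (1.5 equiv), NiBr2·diglyme (10 mol%), (S,S)-4-heptyl-BiOX [(4S,4'S)-4,4'-di(heptan-4-yl)-4,4',5,5'-tetrahydro-2,2'-bioxazole] (12 mol%), Mn powder (3 equiv), Me3SiCl (2.5 equiv), DMA, 10 °C; then pH 5 phosphate buffer–THF, 0 °C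
Reagents that add atoms: none
Why: Proposed new method: zerovalent nickel (from NiBr2·diglyme and Mn) carrying the chiral bioxazoline binds C2=C3 of 9 and Me3SiCl traps the carbonyl oxygen, giving the 1-silyloxyallyl-type nickel homoenolate 11 in which the normally electrophilic C2 is metal-bound and nucleophilic; one-electron reduction by Mn, oxidative addition of the second electrophile 10 and C–C reductive elimination from the trivalent aryl(allyl)nickel at the less hindered allyl terminus C2 give silyl enol ether 12, the ligand pocket deciding which face of the planar chromenyl fragment bonds to the aryl group and so setting (2S), and buffered hydrolysis gives ketone 13 without base or strong acid so the labile benzylic ether centre is not scrambled; the closest known reaction types are the reversed-polarity conjugate addition of enone-derived silyloxyallylnickel reagents to aryl halides, its Ni/Mn/R3SiCl-catalytic reductive conjugate arylation variant, and the enantioconvergent nickel/bioxazoline reductive cross-coupling of secondary benzylic electrophiles with aryl iodides.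

**Compound list**
1 | 1-(2,4,6-trihydroxyphenyl)ethanone | CC(=O)c1c(O)cc(O)cc1O | starting material
2 | 1-(2,6-dihydroxy-4-methoxyphenyl)ethanone | CC(=O)c1c(O)cc(OC)cc1O | intermediate
3 | (E)-1-(2,6-dihydroxy-4-methoxyphenyl)-3-(dimethylamino)prop-2-en-1-one | CN(C)/C=C/C(=O)c1c(O)cc(OC)cc1O | intermediate
4 | 5-hydroxy-7-methoxy-4H-chromen-4-one | COc1cc(O)c2c(c1)OC=CC2=O | intermediate
5 | 1-bromo-3-methylbut-2-ene | CC(C)=CCBr | starting material
6 | 7-methoxy-5-[(3-methylbut-2-en-1-yl)oxy]-4H-chromen-4-one | COc1cc(OCC=C(C)C)c2c(c1)OC=CC2=O | intermediate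
7 | 7-methoxy-6-(2-methylbut-3-en-2-yl)-4H-chromene-4,5(6H)-dione (racemic, centre lost again) | COC1=CC2=C(C(=O)C=CO2)C(=O)C1C(C)(C)C=C | intermediate
8 | 7-methoxy-8-(3-methylbut-2-en-1-yl)-4H-chromene-4,5(8H)-dione (racemic, centre lost again) | COC1=CC(=O)C2=C(OC=CC2=O)C1CC=C(C)C | intermediate
9 | 5-hydroxy-7-methoxy-8-(3-methylbut-2-en-1-yl)-4H-chromen-4-one | COc1cc(O)c2c(c1CC=C(C)C)OC=CC2=O | intermediate
10 | 2-iodo-1,3,5-trimethoxybenzene | COc1cc(OC)c(I)c(OC)c1 | starting material
11 | chloro[5-hydroxy-7-methoxy-8-(3-methylbut-2-en-1-yl)-4-(trimethylsilyloxy)-2H-chromen-2-yl]nickel, bioxazoline-ligated (drawn C2-bound; ligand left out of the SMILES) | C[Si](C)(C)OC1=CC([Ni]Cl)Oc2c1c(O)cc(OC)c2CC=C(C)C | intermediate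
12 | (2S)-7-methoxy-8-(3-methylbut-2-en-1-yl)-2-(2,4,6-trimethoxyphenyl)-4-(trimethylsilyloxy)-2H-chromen-5-ol | COc1cc(OC)c([C@@H]2C=C(O[Si](C)(C)C)c3c(O)cc(OC)c(CC=C(C)C)c3O2)c(OC)c1 | intermediate
13 | (2S)-5-hydroxy-7-methoxy-8-(3-methylbut-2-en-1-yl)-2-(2,4,6-trimethoxyphenyl)-2,3-dihydro-4H-chromen-4-one | COc1cc(OC)c([C@@H]2CC(=O)c3c(O)cc(OC)c(CC=C(C)C)c3O2)c(OC)c1 | target

**Total step count:** 5. **Longest linear sequence:** 5 steps (1 → 2 → 4 → 6 → 9 → 13).

**Three steps most likely to fail**

**Step 5.**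
- The iodide is electron-rich and has two ortho substituents, so its uptake by nickel may lose to hydrodeiodination or to C2–C2' reductive dimerisation of the chromone.
- The level and sense of ee are unknown.
- A racemic Friedel–Crafts attack of a free C–H position of 10 on silyl-activated 9 could erode the ee. DMA and 10 °C are chosen to suppress it.
- The chelated 5-OH is left free because phenols survive Ni/Mn cross-electrophile couplings, and any O-silylation is undone by the buffer.

The fallback sets out from 6 and comes back at 13. The C2–H of 6 is zincated with (2,2,6,6-tetramethylpiperidin-1-yl)ZnCl·LiCl (THF, 25 °C, no added Lewis acid) to [7-methoxy-5-(prenyloxy)-4-oxo-4H-chromen-2-yl]zinc chloride F1, which is still a C2 nucleophile. Negishi coupling with 10 (Pd(OAc)2, SPhos, THF, 50 °C) gives 7-methoxy-5-(prenyloxy)-2-(2,4,6-trimethoxyphenyl)-4H-chromen-4-one F2. Eu(fod)3 in PhCl at 85 °C moves the prenyl group to give 5-hydroxy-7-methoxy-8-prenyl-2-(2,4,6-trimethoxyphenyl)-4H-chromen-4-one F3. Asymmetric copper hydride conjugate reduction then delivers hydride to C2 and gives 13. Its conditions are Cu(OAc)2, the DTBM-SEGPHOS antipode that gives 2S, (EtO)2MeSiH, t-BuOH, toluene, 0 °C.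

**Step 4.** The sequence may stop after the first shift, giving the 6-(1,1-dimethylallyl) phenol, or the ether may simply be cleaved. The fallback sets out from 2 and comes back at 9.
- C-prenylation of 2 with 5 (KOH, H2O–MeOH, 0 °C) gives 1-[2,6-dihydroxy-4-methoxy-3-(3-methylbut-2-en-1-yl)phenyl]ethanone F4.
- TBSCl/imidazole (DMF, 0 °C) silylates the less hindered 6-OH to the mono-silyl ether F5.
- DMF-DMA gives the silyl-protected enaminone F6.
- F6 closes in AcOH at 60 °C through the only free OH, the one next to the prenyl group, to the 5-silyloxy-8-prenylchromone F7.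
- Bu4NF/AcOH then gives 9.

**Step 2.** DMF-DMA can O-methylate the non-chelated phenol of 2 and lower the yield. The fallback sets out from 2 and comes back at 6, bypassing 4.
- Mono-O-prenylation of 2 with 5 (K2CO3, acetone, reflux) gives 1-{2-hydroxy-4-methoxy-6-[(3-methylbut-2-en-1-yl)oxy]phenyl}ethanone F8. Its only remaining OH is chelated and inert to DMF-DMA.
- Condensation with DMF-DMA gives the prenyloxy enaminone F9.
- AcOH at 60 °C is mild enough for the prenyl ether and closes it to 6.

**Further compounds**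
F1 | step 5 | [7-methoxy-5-(3-methylbut-2-en-1-yloxy)-4-oxo-4H-chromen-2-yl]zinc chloride | COc1cc(OCC=C(C)C)c2c(c1)OC([Zn]Cl)=CC2=O
F2 | step 5 | 7-methoxy-5-(3-methylbut-2-en-1-yloxy)-2-(2,4,6-trimethoxyphenyl)-4H-chromen-4-one | COc1cc(OC)c(C2=CC(=O)c3c(OCC=C(C)C)cc(OC)cc3O2)c(OC)c1
F3 | step 5 | 5-hydroxy-7-methoxy-8-(3-methylbut-2-en-1-yl)-2-(2,4,6-trimethoxyphenyl)-4H-chromen-4-one | COc1cc(OC)c(C2=CC(=O)c3c(O)cc(OC)c(CC=C(C)C)c3O2)c(OC)c1
F4 | step 4 | 1-[2,6-dihydroxy-4-methoxy-3-(3-methylbut-2-en-1-yl)phenyl]ethanone | CC(=O)c1c(O)cc(OC)c(CC=C(C)C)c1O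
F5 | step 4 | 1-[6-(tert-butyldimethylsilyloxy)-2-hydroxy-4-methoxy-3-(3-methylbut-2-en-1-yl)phenyl]ethanone | CC(=O)c1c(O[Si](C)(C)C(C)(C)C)cc(OC)c(CC=C(C)C)c1O
F6 | step 4 | (E)-1-[6-(tert-butyldimethylsilyloxy)-2-hydroxy-4-methoxy-3-(3-methylbut-2-en-1-yl)phenyl]-3-(dimethylamino)prop-2-en-1-one | CN(C)/C=C/C(=O)c1c(O[Si](C)(C)C(C)(C)C)cc(OC)c(CC=C(C)C)c1O
F7 | step 4 | 5-(tert-butyldimethylsilyloxy)-7-methoxy-8-(3-methylbut-2-en-1-yl)-4H-chromen-4-one | COc1cc(O[Si](C)(C)C(C)(C)C)c2c(c1CC=C(C)C)OC=CC2=O
F8 | step 2 | 1-{2-hydroxy-4-methoxy-6-[(3-methylbut-2-en-1-yl)oxy]phenyl}ethanone | CC(=O)c1c(O)cc(OC)cc1OCC=C(C)C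
F9 | step 2 | (E)-3-(dimethylamino)-1-{2-hydroxy-4-methoxy-6-[(3-methylbut-2-en-1-yl)oxy]phenyl}prop-2-en-1-one | CN(C)/C=C/C(=O)c1c(O)cc(OC)cc1OCC=C(C)C
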